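## The problem

Compound 13 is 7,3',5'-trihydroxy-5,8,4'-trimethoxyflavone, a 4H-chromen-4-one (benzo ring A fused to pyranone ring C) that carries aryl ring B at C2. It has no stereocentre and no stereogenic double bond, so the task is one of connectivity and of regiochemistry on two crowded, oxygen-rich benzene rings. Ring A is fully differentiated: O1 (on C8a) belongs to ring C, the oxygens on C5 and C8 are methylated, the one on C7 is free, and the 5,7,8 pattern must be obtained free of the isomeric 5,6,7 pattern. The customary building block, an o-hydroxyacetophenone, would be a pentasubstituted benzene with four oxygen atoms in four different states, and a conventional route spends most of its steps on making it and on protecting O7. The C5 methoxy group lies peri to the C4 carbonyl and is the first ether lost to BCl3, BBr3 or AlCl3. A flavone with a free 5-OH can open and reclose in hot acid to the 5,6,7 isomer (Wessely-Moser rearrangement), so late Lewis-acidic deprotection and hot mineral acid are excluded. The three free phenols exclude strong oxidants at the end, and the C2=C3 bond limits reducing conditions. The enabling feature is a hidden mirror plane in ring A. Once C4 is detached from C4a and C2 from O1, ring A is 2,5-dimethoxybenzene-1,3-diol 4, and the plane through C5 and C8 makes O1 equivalent to O7 and C4a equivalent to C6, which are the only ring carbons bearing hydrogen. A reagent that acylates 4 at carbon and then condenses with the neighbouring hydroxyl can therefore give only the 5,7,8 pattern with O7 left free. Ring B has the same local symmetry about its C1'-C4' axis.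

## Retrosynthesis

**13 to 12.** The first cut removes only the two O-CH2Ph bonds at C3' and C5' of ring B, so 13 is traced to its dibenzyl ether 12.
- Ring B must be masked, because free phenols there would compete as nucleophiles while the three-carbon bridge is built.
- Benzyl is preferred to methyl, isopropyl or acyl because it leaves by neutral hydrogenolysis, whereas any Lewis-acidic dealkylation would strip the C5 methoxy group first.
- Ring A carries no protecting group.
- The forward reaction has only to spare the C2=C3 bond.

**12 to 4 and 9 (key disconnection).** Two bonds of ring C are cut together, C4-C4a and O1-C2. This splits 12 into diol 4 (all of ring A) and beta-keto ester 9 (ring B with C2, C3 and C4).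
- Cutting C2-C3 or O1-C2 alone leaves an acylated ring A whose hydroxyls are no longer equivalent and must be told apart by protection.
- Forming O1-C2 first and closing C4-C4a last would need mono-O-alkenylation of 4, which has no built-in brake against reaction at the second hydroxyl, followed by strong acid.
- C-Acylation is self-limiting, since the first acyl group deactivates the ring.
- The precursors are two mirror-symmetric benzenes, each with a single kind of reactive site.
- The forward reaction must deliver lasting C-acylation rather than O-acylation, and attack at the ester-derived carbon rather than at the ketone (flavone, not 4-arylcoumarin). Regiochemistry is not asked of it.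

**9 to 6 and 7, and 6 to 5.** The C2-C3 bond (flavone numbering) is cut. Compound 9 is the crossed Claisen product of the non-enolisable ester 6 and enolate 8 of ethyl acetate 7. This cut is shorter than any route through an aryl alkyne or an acid chloride. Ester 6 is the dibenzyl ether of commercial methyl 3,5-dihydroxy-4-methoxybenzoate 5, which already holds the whole oxygen pattern of ring B with the C4' methyl ether in place, so no selective methylation is needed.

**4 to 3.** Both C-OH bonds of 4 (the future C7-O and C8a-O1 bonds) are cut together and traced to the two C-Br bonds of dibromide 3. The cut keeps the mirror plane, so the twofold forward reaction needs no selectivity and no protecting group. What is asked is a palladium-catalysed hydroxylation that runs to completion at both sites.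

**3 to 2 to 1.** The O-CH3 bond of the future C8 methoxy group and the two C-Br bonds are cut. In 4-methoxyphenol 1 the hydroxyl sends both bromine atoms to its ortho positions, because its para position is held by the methoxy group that becomes C5-OMe. Methylation of 2 then fixes the central methoxy group. The 1,2,3,5 oxygen pattern of ring A is thus set by simple directing effects on a cheap para-disubstituted benzene, and the symmetry is kept until step 6 breaks it once.

## Roads not taken

**Alternative 1:** the most obvious plan cuts C2-C3 and O1-C2.
- *Forward route:* acetophenone A1 would be O-acylated with acid chloride A2. Base would move the acyl group to carbon (Baker-Venkataraman rearrangement) to give diketone A3. Acid would close A3 to the tri-O-benzyl flavone A4, and hydrogenolysis would give 13.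
- *Why the chosen plan is better:* each reaction is safe, but the whole difficulty is moved into A1. Ring A must be acetylated first, and its hydroxyls, no longer equivalent, must then be told apart by a selective benzylation at O7 that serves only to be undone. Counting the preparation of A2, the esterification, the rearrangement and the cyclisation, five or six operations replace what step 6 does in one. The symmetry of 4 would be spent on attaching a two-carbon unit.

**Alternative 2:** cut C4-C4a and O1-C8a, that is, install both neighbouring substituents of ring A on an aryne.
- *Forward route:* fluoride would convert silylaryl triflate A5 into aryne A6. The carboxylate of propiolic acid A7 would add to A6, the aryl anion would attack the acyl carbon (formal C-O insertion), and the resulting o-hydroxyaryl ynone would close to A4.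
- *Why the chosen plan is better:* in a 3-methoxyaryne the nucleophile adds to the carbon remote from OMe. In A6 both aryne carbons have a methoxy neighbour (C5-OMe beside C4a, C8-OMe beside C8a), so the two directing effects cancel. The only remaining bias is the C7 benzyloxy group, which pushes the methyl of C8-OMe towards C8a and shields the very carbon that oxygen must attack, favouring the 6-oxygenated isomer A8. In addition, A5 is a hexasubstituted benzene that is harder to make than 13 itself.

**Alternative 3:** cut C2-C1' and join rings C and B directly.
- *Forward route:* chromone A9 would be arylated at its unfunctionalised C2-H with boronic acid A10 under Pd(OAc)2 and an oxidant (oxidative Heck-type coupling at divalent palladium, C2 being the beta-carbon of the enone) to give 12.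
- *Why the chosen plan is better:* the bond formed is the one bond of 13 that raises no regiochemical question, so the ring A problem is untouched. A9 still has to be made from 4 by acetylation, enaminone formation and cyclisation, and A10 needs a separate halogenation and borylation sequence. The step must also choose beta-hydride elimination over protonation (flavone against flavanone) and must tolerate a free phenol and two electron-rich rings under oxidising conditions.

Key step: step 6

Remark on the chemistry: 13 and all compounds of the main route are achiral and have no stereogenic double bond, so their SMILES strings carry no stereodescriptors.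

## Steps

Step 1
Reactants: 1 4-methoxyphenol
Product: 2 2,6-dibromo-4-methoxyphenol
Conditions: NBS (2.05 equiv), i-Pr2NH (0.1 equiv), CH2Cl2, 0 °C to rt
Reagents that add atoms: N-bromosuccinimide, O=C1CCC(=O)N1Br
Why: Electrophilic aromatic bromination: the hydroxyl is the strongest director of 1 and its para position is blocked by OMe, so both bromine atoms enter ortho to OH. The amine-mediated NBS protocol is a known ortho-selective route to 2,6-dibromophenols and avoids free Br2, and with it oxidation to the quinone.

Step 2
Reactants: 2 2,6-dibromo-4-methoxyphenol
Product: 3 1,3-dibromo-2,5-dimethoxybenzene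
Conditions: MeI (1.5 equiv), K2CO3 (2 equiv), acetone, reflux
Reagents that add atoms: iodomethane, CI
Why: Williamson ether synthesis: the acidic dibromophenol is readily deprotonated and the small electrophile reaches the flanked oxygen. This places the future C8 methoxy group between two equivalent C-Br bonds.

Step 3
Reactants: 3 1,3-dibromo-2,5-dimethoxybenzene
Product: 4 2,5-dimethoxybenzene-1,3-diol
Conditions: Pd2(dba)3 (2 mol %), t-BuXPhos (8 mol %), KOH (6 equiv), 1,4-dioxane-H2O (1:1), 100 °C, Ar; then 2 M HCl, 0 °C
Reagents that add atoms: potassium hydroxide, [K+].[OH-]
Why: Palladium-catalysed hydroxylation of aryl bromides (C-O cross-coupling with hydroxide): the bulky biaryl phosphine favours C-O reductive elimination from the arylpalladium hydroxide and holds back diaryl ether formation. Both C-Br bonds are equivalent, so no selectivity is asked, and the methyl ethers are inert to aqueous base.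

Step 4
Reactants: 5 methyl 3,5-dihydroxy-4-methoxybenzoate
Product: 6 methyl 3,5-bis(benzyloxy)-4-methoxybenzoate
Conditions: BnBr (2.3 equiv), K2CO3 (3 equiv), DMF, 60 °C
Reagents that add atoms: benzyl bromide, BrCc1ccccc1
Why: Twofold Williamson ether synthesis on two equivalent phenols; the methyl ester and the methyl ether are untouched by carbonate base.

Step 5
Reactants: 6 methyl 3,5-bis(benzyloxy)-4-methoxybenzoate; 7 ethyl acetate
Product: 9 ethyl 3-[3,5-bis(benzyloxy)-4-methoxyphenyl]-3-oxopropanoate, via lithium enolate 8 (not isolated)
Conditions: 7 (2.5 equiv), LiN(SiMe3)2 (3 equiv), THF, -78 °C; then 6, -78 °C to rt; then 1 M HCl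
Reagents that add atoms: none
Why: Crossed Claisen condensation: 6 has no alpha-hydrogen and can only accept, preformed enolate 8 is the only donor, and deprotonation of 9 by the excess base drives the equilibrium. Benzyl and methyl ethers are inert.

Step 6
Reactants: 4 2,5-dimethoxybenzene-1,3-diol; 9 ethyl 3-[3,5-bis(benzyloxy)-4-methoxyphenyl]-3-oxopropanoate
Product: 12 2-[3,5-bis(benzyloxy)-4-methoxyphenyl]-7-hydroxy-5,8-dimethoxy-4H-chromen-4-one, via aroylketene 10 (not isolated), via o-hydroxyaryl 1,3-diketone 11 (not isolated)
Conditions: 4 (1 equiv), 9 (1.5 equiv), neat melt, 240 °C (microwave, open vessel, Ar stream), 10-20 min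
Reagents that add atoms: none
Why: Above about 200 °C 9 loses ethanol through a six-centre elimination and gives aroylketene 10, which 4 traps reversibly at oxygen and irreversibly at carbon. Attack of a ring carbon ortho to a hydroxyl on the ketene carbon, with the phenolic proton passed to the ketene oxygen in a cyclic hydrogen-bonded array, forms the C4-C4a bond and, after rearomatisation, diketone 11. The hydroxyl on C8a then adds to the aroyl carbonyl (6-exo-trig) and loss of water closes ring C at O1-C2, which makes the sequence irreversible and drains the O-acyl side equilibrium. The closest known reaction type is the Mentzer pyrone synthesis, the uncatalysed thermal condensation of resorcinols and phloroglucinols with beta-keto esters, also run solvent-free under microwave heating with aroylacetates to give flavones. Site selectivity is secured by the mirror plane of 4: C4 and C6 are its only C-H positions, they are equivalent, and each is ortho to one OH, para to the other and ortho to the C5 methoxy group, so only one C-acyl compound can form. The new ketone has one OH and one OMe as ortho neighbours, so only one ring closure is possible and the unused hydroxyl becomes the free 7-OH without protection. The absence of an acid catalyst leaves the aroyl carbonyl unactivated, which disfavours the Pechmann-type attack of the ring carbon on the ketone that leads to a 4-arylcoumarin, and a second annulation at C6 is held back because the donors of ring A in 12 are tied up in conjugation with the C4 carbonyl. No stereocentre is formed.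

Step 7
Reactants: 12 2-[3,5-bis(benzyloxy)-4-methoxyphenyl]-7-hydroxy-5,8-dimethoxy-4H-chromen-4-one
Product: 13 2-(3,5-dihydroxy-4-methoxyphenyl)-7-hydroxy-5,8-dimethoxy-4H-chromen-4-one (CNP0218554.0)
Conditions: H2 (1 atm), Pd/C (10 wt %), EtOAc-MeOH, rt
Reagents that add atoms: none
Why: Hydrogenolysis of aryl benzyl ethers under neutral conditions: the methyl ethers, including the labile one at C5, and the vinylogous ester of ring C should not be attacked at 1 atm and room temperature. No acid is present that could start a Wessely-Moser isomerisation.

## Compound list

1 | 4-methoxyphenol | COc1ccc(O)cc1 | starting material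
2 | 2,6-dibromo-4-methoxyphenol | COc1cc(Br)c(O)c(Br)c1 | intermediate
3 | 1,3-dibromo-2,5-dimethoxybenzene | COc1cc(Br)c(OC)c(Br)c1 | intermediate
4 | 2,5-dimethoxybenzene-1,3-diol | COc1cc(O)c(OC)c(O)c1 | intermediate
5 | methyl 3,5-dihydroxy-4-methoxybenzoate | COC(=O)c1cc(O)c(OC)c(O)c1 | starting material
6 | methyl 3,5-bis(benzyloxy)-4-methoxybenzoate | COC(=O)c1cc(OCc2ccccc2)c(OC)c(OCc2ccccc2)c1 | intermediate
7 | ethyl acetate | CCOC(C)=O | starting material
8 | lithium 1-ethoxyethen-1-olate (lithium enolate of 7, not isolated) | [Li+].[O-]C(=C)OCC | intermediate
9 | ethyl 3-[3,5-bis(benzyloxy)-4-methoxyphenyl]-3-oxopropanoate | CCOC(=O)CC(=O)c1cc(OCc2ccccc2)c(OC)c(OCc2ccccc2)c1 | intermediate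
10 | 3-[3,5-bis(benzyloxy)-4-methoxyphenyl]-3-oxoprop-1-en-1-one (aroylketene, not isolated) | O=C=CC(=O)c1cc(OCc2ccccc2)c(OC)c(OCc2ccccc2)c1 | intermediate
11 | 1-[3,5-bis(benzyloxy)-4-methoxyphenyl]-3-(2,4-dihydroxy-3,6-dimethoxyphenyl)propane-1,3-dione (not isolated) | COc1cc(O)c(OC)c(O)c1C(=O)CC(=O)c1cc(OCc2ccccc2)c(OC)c(OCc2ccccc2)c1 | intermediate
12 | 2-[3,5-bis(benzyloxy)-4-methoxyphenyl]-7-hydroxy-5,8-dimethoxy-4H-chromen-4-one | COc1cc(O)c(OC)c2oc(-c3cc(OCc4ccccc4)c(OC)c(OCc4ccccc4)c3)cc(=O)c12 | intermediate
13 | 2-(3,5-dihydroxy-4-methoxyphenyl)-7-hydroxy-5,8-dimethoxy-4H-chromen-4-one | COc1c(O)cc(-c2cc(=O)c3c(OC)cc(O)c(OC)c3o2)cc1O | target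

## Step count and least certain steps

Total step count: 7. Longest linear sequence: 5 steps (steps 1, 2, 3, 6 and 7). The ring B branch (steps 4 and 5) joins at step 6.

**Step 6 (key step).**
- *What may go wrong:* the ketene source may be used up faster than ring A is acylated at carbon. Reversible O-acylation ties up both partners, and the water released by the ring closure hydrolyses and decarboxylates the keto ester. Long heating then decomposes the electron-rich diol, and excess ketene may esterify the free C7 hydroxyl.
- *Fallback:* the two bonds are made one at a time under ionic conditions. The fallback sets out from 4 (with 6 as partner) and comes back to the route at 11.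
  - Friedel-Crafts acetylation of 4 (Ac2O, BF3·OEt2, 60 °C), still regiochemically unambiguous because of the mirror plane, would give 1-(2,4-dihydroxy-3,6-dimethoxyphenyl)ethan-1-one F1.
  - The lithium polyanion of F1 (LiN(SiMe3)2, 4.5 equiv, THF, -78 °C to rt) would undergo a crossed Claisen condensation with ester 6 to give 11.
  - Here 11 is isolated and closed to 12 with catalytic p-TsOH in refluxing toluene.

**Step 3.**
- *What may go wrong:* after the first hydroxylation the remaining C-Br bond sits in an electron-rich phenoxide. Oxidative addition to zerovalent palladium slows, the reaction may stall halfway, and hydrodebromination, aryl ether formation between phenoxide and unreacted C-Br bonds, or air oxidation of the product dianion can take over.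
- *Fallback:* both C-Br bonds are converted before any phenoxide exists. The fallback sets out from 3 and comes back at 4.
  - Twofold Miyaura borylation (B2pin2, Pd(dppf)Cl2, KOAc, dioxane, 90 °C) would give 2,2'-(2,5-dimethoxy-1,3-phenylene)bis(4,4,5,5-tetramethyl-1,3,2-dioxaborolane) F2.
  - Mild oxidation of F2 (NaBO3·4H2O, THF-H2O, rt) would give 4.

**Step 5.**
- *What may go wrong:* self-condensation of enolate 8 on warming may outrun acylation by the only moderately electrophilic, electron-rich ester, leaving incomplete conversion and ester exchange.
- *Fallback:* the ester enolate is replaced by a decarboxylative malonate acylation (Masamune-Brooks type). The fallback sets out from 6 and comes back at 9.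
  - Saponification (LiOH, THF-H2O) would give 3,5-bis(benzyloxy)-4-methoxybenzoic acid F3.
  - Carbonyldiimidazole would convert F3 into [3,5-bis(benzyloxy)-4-methoxyphenyl](1H-imidazol-1-yl)methanone F4.
  - F4 with potassium ethyl malonate, MgCl2 and Et3N in MeCN would give 9 after loss of CO2.

**Step 7.**
- *What may go wrong:* saturation of the C2=C3 bond may compete with cleavage of the second benzyl ether, made worse by the poor solubility of partly deprotected material, which prolongs the reaction.
- *Fallback:* the order of events is changed so that hydrogen never meets ring C. The fallback sets out from 9 and comes back at 13.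
  - Hydrogenolysis of 9 (H2, Pd/C, EtOAc, rt) would give ethyl 3-(3,5-dihydroxy-4-methoxyphenyl)-3-oxopropanoate F5.
  - F5 would be melted with 4 under the conditions of step 6.
  - The reaction would pass through 3-(3,5-dihydroxy-4-methoxyphenyl)-3-oxoprop-1-en-1-one F6 and 1-(2,4-dihydroxy-3,6-dimethoxyphenyl)-3-(3,5-dihydroxy-4-methoxyphenyl)propane-1,3-dione F7 and give 13 directly. O-Acylation of the ring B phenols is reversible at that temperature.

## Further compounds

F1 | step 6 | 1-(2,4-dihydroxy-3,6-dimethoxyphenyl)ethan-1-one | CC(=O)c1c(O)c(OC)c(O)cc1OC
F2 | step 3 | 2,2'-(2,5-dimethoxy-1,3-phenylene)bis(4,4,5,5-tetramethyl-1,3,2-dioxaborolane) | COc1cc(B2OC(C)(C)C(C)(C)O2)c(OC)c(B2OC(C)(C)C(C)(C)O2)c1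
F3 | step 5 | 3,5-bis(benzyloxy)-4-methoxybenzoic acid | COc1c(OCc2ccccc2)cc(C(=O)O)cc1OCc1ccccc1
F4 | step 5 | [3,5-bis(benzyloxy)-4-methoxyphenyl](1H-imidazol-1-yl)methanone | COc1c(OCc2ccccc2)cc(C(=O)n2ccnc2)cc1OCc1ccccc1
F5 | step 7 | ethyl 3-(3,5-dihydroxy-4-methoxyphenyl)-3-oxopropanoate | CCOC(=O)CC(=O)c1cc(O)c(OC)c(O)c1
F6 | step 7 | 3-(3,5-dihydroxy-4-methoxyphenyl)-3-oxoprop-1-en-1-one | O=C=CC(=O)c1cc(O)c(OC)c(O)c1
F7 | step 7 | 1-(2,4-dihydroxy-3,6-dimethoxyphenyl)-3-(3,5-dihydroxy-4-methoxyphenyl)propane-1,3-dione | COc1cc(O)c(OC)c(O)c1C(=O)CC(=O)c1cc(O)c(OC)c(O)c1
A1 | alternative 1 | 1-[4-(benzyloxy)-2-hydroxy-3,6-dimethoxyphenyl]ethan-1-one | CC(=O)c1c(O)c(OC)c(OCc2ccccc2)cc1OC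
A2 | alternative 1 | 3,5-bis(benzyloxy)-4-methoxybenzoyl chloride | COc1c(OCc2ccccc2)cc(C(=O)Cl)cc1OCc1ccccc1
A3 | alternative 1 | 1-[4-(benzyloxy)-2-hydroxy-3,6-dimethoxyphenyl]-3-[3,5-bis(benzyloxy)-4-methoxyphenyl]propane-1,3-dione | COc1cc(OCc2ccccc2)c(OC)c(O)c1C(=O)CC(=O)c1cc(OCc2ccccc2)c(OC)c(OCc2ccccc2)c1
A4 | alternative 1 | 7-(benzyloxy)-2-[3,5-bis(benzyloxy)-4-methoxyphenyl]-5,8-dimethoxy-4H-chromen-4-one | COc1cc(OCc2ccccc2)c(OC)c2oc(-c3cc(OCc4ccccc4)c(OC)c(OCc4ccccc4)c3)cc(=O)c12
A5 | alternative 2 | 3-(benzyloxy)-2,5-dimethoxy-6-(trimethylsilyl)phenyl trifluoromethanesulfonate | COc1cc(OCc2ccccc2)c(OC)c(OS(=O)(=O)C(F)(F)F)c1[Si](C)(C)C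
A6 | alternative 2 | 4-(benzyloxy)-3,6-dimethoxybenzyne (1,2-didehydrobenzene) | COC1=CC(OCc2ccccc2)=C(OC)C#C1
A7 | alternative 2 | 3-[3,5-bis(benzyloxy)-4-methoxyphenyl]prop-2-ynoic acid | COc1c(OCc2ccccc2)cc(C#CC(=O)O)cc1OCc1ccccc1
A8 | alternative 2 | 6-(benzyloxy)-2-[3,5-bis(benzyloxy)-4-methoxyphenyl]-5,8-dimethoxy-4H-chromen-4-one | COc1cc(OCc2ccccc2)c(OC)c2c1oc(-c1cc(OCc3ccccc3)c(OC)c(OCc3ccccc3)c1)cc2=O
A9 | alternative 3 | 7-hydroxy-5,8-dimethoxy-4H-chromen-4-one | COc1cc(O)c(OC)c2occc(=O)c12
A10 | alternative 3 | [3,5-bis(benzyloxy)-4-methoxyphenyl]boronic acid | COc1c(OCc2ccccc2)cc(B(O)O)cc1OCc1ccccc1
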